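**Plan**

Numbering: C1 = CH(aryl), C2 = CH(CO2R), C3(CO2R)=C4H, ring A = C4a–C8a with O7 and O8 (C8 next to C8a). The target reads (1R,2S), which is trans, and both side-chain carbinol carbons are R.
Enabling feature: C1 carries only H, the pendant catechol ring, C2 and C8a. It is therefore the carbonyl carbon of protocatechualdehyde, inserted between the α-carbon C2 of an E-arylidenesuccinate and the ring-A carbon C8a next to O8.
Cuts: first the two ester O–CH bonds to the dihydroxyphenyllactate units, then C1–C8a and C1–C2 together (ring B), then C3=C4 of the arylidenesuccinate.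
Forward: ring A is bought as an aromatic aldehyde and receives silicon at the future C8a, and a Stobbe condensation sets C3=C4. Ring B, the only ring made, closes in a [5+1] aldol/ipso-Friedel–Crafts annulation; the side chains are joined last and all benzyl groups fall in one step.
Stereochemistry: C2 comes from (R)-4-benzyl-2-oxazolidinone in a boron aldol, and C1 is relayed trans from C2 in the cationic closure. Both side-chain centres come from L-DOPA (retentive diazotisation to S, Mitsunobu inversion to R).

Key step: step 8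

Assumption: the boron dienolate is taken to follow the usual facial sense of oxazolidinone syn-aldols, under which the (R)-auxiliary delivers the C2 geometry of the target; reagent amounts are indicative.

**Step 1**
Reactants: 1 2-bromo-3-hydroxy-4-methoxybenzaldehyde (2-bromoisovanillin)
Product: 2 2-bromo-3,4-dihydroxybenzaldehyde
Conditions: BBr3, CH2Cl2, −78 °C → rt; H2O
Reagents that add atoms: none
Why: Lewis-acid ether cleavage: BBr3 binds the methoxy oxygen beside the free phenol and bromide removes the methyl group by SN2, conditions under which the aryl bromide and the deactivated aldehyde should persist.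

**Step 2**
Reactants: 2 2-bromo-3,4-dihydroxybenzaldehyde
Product: 3 3,4-bis(benzyloxy)-2-bromobenzaldehyde
Conditions: BnBr, K2CO3, DMF, rt → 50 °C
Reagents that add atoms: benzyl bromide, BrCc1ccccc1
Why: Twofold Williamson ether synthesis on the acidic catechol; benzyl is chosen because it survives organolithium, boron triflate and hydroperoxide and can be removed at the end without hydrogen.

**Step 3**
Reactants: 3 3,4-bis(benzyloxy)-2-bromobenzaldehyde
Product: 4 1,2-bis(benzyloxy)-3-bromo-4-(dimethoxymethyl)benzene
Conditions: HC(OMe)3, cat. p-TsOH, MeOH, reflux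
Reagents that add atoms: trimethyl orthoformate, COC(OC)OC
Why: Acid-catalysed acetalisation, driven by the orthoformate as water scavenger, masks the aldehyde against n-BuLi.

**Step 4**
Reactants: 4 1,2-bis(benzyloxy)-3-bromo-4-(dimethoxymethyl)benzene
Product: 7 3,4-bis(benzyloxy)-2-(trimethylsilyl)benzaldehyde, via aryllithium 5 (not isolated), via silylated dimethyl acetal 6 (not isolated)
Conditions: n-BuLi, THF, −78 °C; TMSCl, −78 °C → rt; then 1 M HCl, THF, rt
Reagents that add atoms: n-butyllithium, [Li]CCCC (lithium of 5 only); chlorotrimethylsilane, C[Si](C)(C)Cl; water, O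
Why: Bromine–lithium exchange at −78 °C outruns benzylic deprotonation and gives an aryllithium held by two flanking oxygen donors, TMSCl silylates it, and dilute aqueous acid hydrolyses the acetal far faster than it protodesilylates a ring carbon ortho to the emerging formyl group.

**Step 5**
Reactants: 7 3,4-bis(benzyloxy)-2-(trimethylsilyl)benzaldehyde; 8 dimethyl succinate
Product: 9 (3E)-4-[3,4-bis(benzyloxy)-2-(trimethylsilyl)phenyl]-3-(methoxycarbonyl)but-3-enoic acid
Conditions: t-BuOK, t-BuOH/THF, 0 °C → rt; cold 1 M HCl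
Reagents that add atoms: none
Why: Stobbe condensation: aldol addition, lactonisation and E1cB ring opening turn exactly one ester into the carboxylate and place the aryl group cis to the CH2CO2H arm (E), the geometry ring B needs; short contact at or below room temperature is chosen to spare the aryl–silicon bond.

**Step 6**
Reactants: 9 (3E)-4-[3,4-bis(benzyloxy)-2-(trimethylsilyl)phenyl]-3-(methoxycarbonyl)but-3-enoic acid; 10 (R)-4-benzyl-2-oxazolidinone
Product: 12 methyl (2E)-2-{2-[(4R)-4-benzyl-2-oxo-1,3-oxazolidin-3-yl]-2-oxoethyl}-3-[3,4-bis(benzyloxy)-2-(trimethylsilyl)phenyl]prop-2-enoate, via mixed pivalic anhydride 11 (not isolated)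
Conditions: PivCl, Et3N, THF, −20 °C; then LiCl, 10, −20 °C → rt
Reagents that add atoms: pivaloyl chloride, CC(C)(C)C(=O)Cl (pivaloyl unit of 11 only)
Why: Mixed-anhydride N-acylation of the oxazolidinone in its LiCl/Et3N variant needs no strong base, so the acidic allylic CH2, the E alkene and the aryl silane should be left alone, and the hindered pivaloyl carbonyl directs attack to the substrate carbonyl.

**Step 7**
Reactants: 13 3,4-dihydroxybenzaldehyde (protocatechualdehyde)
Product: 14 3,4-bis(benzyloxy)benzaldehyde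
Conditions: BnBr, K2CO3, DMF, rt → 50 °C
Reagents that add atoms: benzyl bromide, BrCc1ccccc1
Why: Twofold Williamson ether synthesis gives the C1 linchpin with a para-oxygen that will later stabilise the C1 cation.

**Step 8**
Reactants: 12 E-arylidenesuccinate imide with SiMe3 on the future C8a; 14 3,4-bis(benzyloxy)benzaldehyde
Product: 17 methyl (1R,2S)-7,8-bis(benzyloxy)-1-[3,4-bis(benzyloxy)phenyl]-2-{[(4R)-4-benzyl-2-oxo-1,3-oxazolidin-3-yl]carbonyl}-1,2-dihydronaphthalene-3-carboxylate, via boron Z-dienolate 15 (not isolated), via boron syn-aldolate 16 (not isolated)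
Conditions: Bu2BOTf (1.15 equiv), iPr2NEt (1.25 equiv), CH2Cl2, −78 → 0 °C; 14, −78 → 0 °C; then TMSOTf (0.3 equiv), −78 → −20 °C; pH 7 buffer
Reagents that add atoms: dibutylboron triflate, CCCCB(CCCC)OS(=O)(=O)C(F)(F)F (Bu2B unit of 15 and 16 only)
Why: Proposed new method: soft enolisation gives the Z-boron dienolate 15, which adds through its α-carbon C2 to aldehyde 14 in a closed Zimmerman–Traxler chair (C1–C2); catalytic TMSOTf then ionises the benzylic C1–O–B bond of 16 to a para-oxygen-stabilised, quinone-methide-like cation that the silicon-bearing C8a attacks (C1–C8a), and the departing Me3Si+ regenerates TMSOTf, so no proton is released at any stage. The closest known reaction types are the oxazolidinone boron syn-aldol of β,γ-unsaturated imides, the acid cyclisation of α-(hydroxybenzyl) arylidenesuccinates to 1-aryl-1,2-dihydronaphthalenes, and silicon-directed ipso ring closures of the Pictet–Spengler type; only their union in one flask, on the boron aldolate itself, is new. Ring B closes in a six-membered cationic ipso-Friedel–Crafts mode (6-endo with respect to the C4a–C8a arene bond), which the E geometry of C3=C4 allows because it holds ring A cis to C2. C2 is set by the (R)-benzyl group of the auxiliary, which exposes one dienolate face in the dipole-opposed chair (open-chain descriptor R, becoming S in 17 by priority change only); the carbinol configuration is erased on ionisation and C1 is reset trans to the C2 acyl group in the half-chair. The step needs α- over γ-attack (cyclic boron transition state, aryl-blocked C4), C8a over the open C5 para to O8 (β-silicon stabilisation of the ipso Wheland ion), and closure over protodesilylation or loss of the C2 proton (aprotic Lewis-acid medium in which iPr2NEt·HOTf is the only, very weak, proton source, and low temperature).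

**Step 9**
Reactants: 17 protected core with C3 methyl ester and C2 acyl oxazolidinone
Product: 19 (1R,2S)-7,8-bis(benzyloxy)-1-[3,4-bis(benzyloxy)phenyl]-3-(methoxycarbonyl)-1,2-dihydronaphthalene-2-carboxylic acid, via peroxy acid 18 (not isolated)
Conditions: LiOH, H2O2, THF/H2O, 0 °C; Na2SO3; 1 M HCl
Reagents that add atoms: hydrogen peroxide, OO
Why: Hydroperoxide cleavage of an N-acyl oxazolidinone: the small, weakly basic HOO− attacks the exocyclic carbonyl even of a hindered imide, leaves the C2–H and the conjugated methyl ester untouched at 0 °C, and sulfite reduces the peroxy acid; the auxiliary is recovered.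

**Step 10**
Reactants: 19 C2 acid, C3 methyl ester
Product: 20 (1R,2S)-7,8-bis(benzyloxy)-1-[3,4-bis(benzyloxy)phenyl]-1,2-dihydronaphthalene-2,3-dicarboxylic acid
Conditions: LiOH, THF/MeOH/H2O, 40 °C; 1 M HCl
Reagents that add atoms: lithium hydroxide, [Li+].[OH-]
Why: Saponification (BAc2) of the conjugated methyl ester; because C2 now bears a carboxylate its α-proton is no longer acidic, so epimerisation at C2 and migration of C3=C4 should not compete.

**Step 11**
Reactants: 21 L-DOPA
Product: 22 (2S)-3-(3,4-dihydroxyphenyl)-2-hydroxypropanoic acid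
Conditions: NaNO2 (slow addition), 1 M H2SO4, Ar, 0 °C → rt
Reagents that add atoms: water, O
Why: Diazotisation–hydrolysis of an α-amino acid with net retention (double inversion through carboxylate participation) converts the S amine into the S alcohol; slow nitrite addition in the cold keeps nitrous acid low and limits attack on the catechol.

**Step 12**
Reactants: 22 (2S)-3-(3,4-dihydroxyphenyl)-2-hydroxypropanoic acid
Product: 23 benzyl (2S)-3-[3,4-bis(benzyloxy)phenyl]-2-hydroxypropanoate
Conditions: BnBr (3.1 equiv), K2CO3, DMF, rt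
Reagents that add atoms: benzyl bromide, BrCc1ccccc1
Why: Carboxylate and phenoxide alkylation (Williamson type): K2CO3 deprotonates only the acid and the two phenols, so the secondary alcohol stays free and the stereocentre is not touched.

**Step 13**
Reactants: 20 protected diacid; 23 benzyl (2S)-3-[3,4-bis(benzyloxy)phenyl]-2-hydroxypropanoate (two units incorporated)
Product: 24 bis{(2R)-1-(benzyloxy)-3-[3,4-bis(benzyloxy)phenyl]-1-oxopropan-2-yl} (1R,2S)-7,8-bis(benzyloxy)-1-[3,4-bis(benzyloxy)phenyl]-1,2-dihydronaphthalene-2,3-dicarboxylate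
Conditions: 23 (2.4 equiv), PPh3, DIAD, toluene/THF, 0 °C; then 20 (slow addition), 0 °C → rt
Reagents that add atoms: none
Why: Twofold Mitsunobu esterification: each carboxylate displaces the alkoxyphosphonium ion of the α-hydroxy ester by SN2, inverting S to R, while C1 and C2 are safe because the acids act only as nucleophiles under neutral conditions; the alcohol is activated before the diacid is added to disfavour acyloxyphosphonium formation.

**Step 14**
Reactants: 24 decabenzyl-protected target
Product: 25 bis[(1R)-1-carboxy-2-(3,4-dihydroxyphenyl)ethyl] (1R,2S)-1-(3,4-dihydroxyphenyl)-7,8-dihydroxy-1,2-dihydronaphthalene-2,3-dicarboxylate (CNP0244800.2)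
Conditions: BCl3, pentamethylbenzene, CH2Cl2, −78 → 0 °C; then H2O
Reagents that add atoms: none
Why: Lewis-acid debenzylation with a non-basic cation scavenger: BCl3 cleaves the eight aryl benzyl ethers in the cold and the two benzyl esters on warming, pentamethylbenzene traps each benzyl cation by Friedel–Crafts alkylation, and both the C3=C4 bond (which hydrogenolysis would endanger) and the two secondary esters (whose α-carbonyl carbons cannot ionise) remain.

**Compound list**

1 | 2-bromo-3-hydroxy-4-methoxybenzaldehyde | COc1ccc(C=O)c(Br)c1O | starting material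
2 | 2-bromo-3,4-dihydroxybenzaldehyde | O=Cc1ccc(O)c(O)c1Br | intermediate
3 | 3,4-bis(benzyloxy)-2-bromobenzaldehyde | O=Cc1ccc(OCc2ccccc2)c(OCc2ccccc2)c1Br | intermediate
4 | 1,2-bis(benzyloxy)-3-bromo-4-(dimethoxymethyl)benzene | COC(OC)c1ccc(OCc2ccccc2)c(OCc2ccccc2)c1Br | intermediate
5 | [2,3-bis(benzyloxy)-6-(dimethoxymethyl)phenyl]lithium (not isolated) | COC(OC)c1ccc(OCc2ccccc2)c(OCc2ccccc2)c1[Li] | intermediate
6 | [2,3-bis(benzyloxy)-6-(dimethoxymethyl)phenyl]trimethylsilane (not isolated) | COC(OC)c1ccc(OCc2ccccc2)c(OCc2ccccc2)c1[Si](C)(C)C | intermediate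
7 | 3,4-bis(benzyloxy)-2-(trimethylsilyl)benzaldehyde | O=Cc1ccc(OCc2ccccc2)c(OCc2ccccc2)c1[Si](C)(C)C | intermediate
8 | dimethyl succinate | COC(=O)CCC(=O)OC | starting material
9 | (3E)-4-[3,4-bis(benzyloxy)-2-(trimethylsilyl)phenyl]-3-(methoxycarbonyl)but-3-enoic acid | COC(=O)/C(CC(=O)O)=C/c1ccc(OCc2ccccc2)c(OCc2ccccc2)c1[Si](C)(C)C | intermediate
10 | (R)-4-benzyl-2-oxazolidinone | O=C1N[C@H](Cc2ccccc2)CO1 | starting material
11 | mixed anhydride of 9 with pivalic acid (not isolated) | COC(=O)/C(CC(=O)OC(=O)C(C)(C)C)=C/c1ccc(OCc2ccccc2)c(OCc2ccccc2)c1[Si](C)(C)C | intermediate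
12 | methyl (2E)-2-{2-[(4R)-4-benzyl-2-oxo-1,3-oxazolidin-3-yl]-2-oxoethyl}-3-[3,4-bis(benzyloxy)-2-(trimethylsilyl)phenyl]prop-2-enoate (key-step precursor) | COC(=O)/C(CC(=O)N1[C@H](Cc2ccccc2)COC1=O)=C/c1ccc(OCc2ccccc2)c(OCc2ccccc2)c1[Si](C)(C)C | intermediate
13 | 3,4-dihydroxybenzaldehyde | O=Cc1ccc(O)c(O)c1 | starting material
14 | 3,4-bis(benzyloxy)benzaldehyde | O=Cc1ccc(OCc2ccccc2)c(OCc2ccccc2)c1 | intermediate
15 | dibutylboron Z-dienolate of 12 (O–B cis to C3; C3=C4 E; not isolated) | COC(=O)/C(/C=C(\OB(CCCC)CCCC)N1[C@H](Cc2ccccc2)COC1=O)=C/c1ccc(OCc2ccccc2)c(OCc2ccccc2)c1[Si](C)(C)C | intermediate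
16 | dibutylboron syn-aldolate (open chain: C2 R, C1 R; O–BBu2 on C1; not isolated) | COC(=O)/C(=C/c1ccc(OCc2ccccc2)c(OCc2ccccc2)c1[Si](C)(C)C)[C@H]([C@@H](OB(CCCC)CCCC)c1ccc(OCc2ccccc2)c(OCc2ccccc2)c1)C(=O)N1[C@H](Cc2ccccc2)COC1=O | intermediate
17 | methyl (1R,2S)-7,8-bis(benzyloxy)-1-[3,4-bis(benzyloxy)phenyl]-2-{[(4R)-4-benzyl-2-oxo-1,3-oxazolidin-3-yl]carbonyl}-1,2-dihydronaphthalene-3-carboxylate (key-step product) | COC(=O)C1=Cc2ccc(OCc3ccccc3)c(OCc3ccccc3)c2[C@@H](c2ccc(OCc3ccccc3)c(OCc3ccccc3)c2)[C@@H]1C(=O)N1[C@H](Cc2ccccc2)COC1=O | intermediate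
18 | (1R,2S)-C2 peroxy acid of the core, C3 methyl ester (not isolated) | COC(=O)C1=Cc2ccc(OCc3ccccc3)c(OCc3ccccc3)c2[C@@H](c2ccc(OCc3ccccc3)c(OCc3ccccc3)c2)[C@@H]1C(=O)OO | intermediate
19 | (1R,2S)-7,8-bis(benzyloxy)-1-[3,4-bis(benzyloxy)phenyl]-3-(methoxycarbonyl)-1,2-dihydronaphthalene-2-carboxylic acid | COC(=O)C1=Cc2ccc(OCc3ccccc3)c(OCc3ccccc3)c2[C@@H](c2ccc(OCc3ccccc3)c(OCc3ccccc3)c2)[C@@H]1C(=O)O | intermediate
20 | (1R,2S)-7,8-bis(benzyloxy)-1-[3,4-bis(benzyloxy)phenyl]-1,2-dihydronaphthalene-2,3-dicarboxylic acid | O=C(O)C1=Cc2ccc(OCc3ccccc3)c(OCc3ccccc3)c2[C@@H](c2ccc(OCc3ccccc3)c(OCc3ccccc3)c2)[C@@H]1C(=O)O | intermediate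
21 | L-DOPA | N[C@@H](Cc1ccc(O)c(O)c1)C(=O)O | starting material
22 | (2S)-3-(3,4-dihydroxyphenyl)-2-hydroxypropanoic acid | O[C@@H](Cc1ccc(O)c(O)c1)C(=O)O | intermediate
23 | benzyl (2S)-3-[3,4-bis(benzyloxy)phenyl]-2-hydroxypropanoate | O[C@@H](Cc1ccc(OCc2ccccc2)c(OCc2ccccc2)c1)C(=O)OCc1ccccc1 | intermediate
24 | decabenzyl-protected target, (1R,2S), both side chains R | O=C(O[C@H](Cc1ccc(OCc2ccccc2)c(OCc2ccccc2)c1)C(=O)OCc1ccccc1)C1=Cc2ccc(OCc3ccccc3)c(OCc3ccccc3)c2[C@@H](c2ccc(OCc3ccccc3)c(OCc3ccccc3)c2)[C@@H]1C(=O)O[C@H](Cc1ccc(OCc2ccccc2)c(OCc2ccccc2)c1)C(=O)OCc1ccccc1 | intermediate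
25 | CNP0244800.2, (1R,2S), both side chains R | O=C(O[C@H](Cc1ccc(O)c(O)c1)C(=O)O)C1=Cc2ccc(O)c(O)c2[C@@H](c2ccc(O)c(O)c2)[C@@H]1C(=O)O[C@H](Cc1ccc(O)c(O)c1)C(=O)O | target

Total step count: 14
Longest linear sequence: 11 steps (1, 2, 3, 4, 5, 6, 8, 9, 10, 13, 14)

**Steps most likely to fail**

**Step 8.**
- Protodesilylation of ring A ahead of ring closure would hand the closure to the open position para to O8.
- Loss of the C2 proton from the C1 cation would erase the auxiliary-set centre.
- Crowding around the dienolate may slow the aldol addition or invite retro-aldol cleavage once the Lewis acid is present.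

The fallback uses known chemistry, sets out from 12 and 14 and returns at 17. The two bond formations are uncoupled. The boron aldol is run alone through 15 and 16 and worked up with pH 7 buffer/MeOH/H2O2. This releases and allows purification of the syn-aldol methyl (2E)-2-[(1R,2R)-1-{[(4R)-4-benzyl-2-oxo-1,3-oxazolidin-3-yl]carbonyl}-2-[3,4-bis(benzyloxy)phenyl]-2-hydroxyethyl]-3-[3,4-bis(benzyloxy)-2-(trimethylsilyl)phenyl]prop-2-enoate F1 as a single diastereomer. In a second flask, free of amine salt and boron residues, the carbinol is ionised with BF3·OEt2 in CH2Cl2 at −78 → −20 °C. This is the established acid cyclisation of benzylic aldol adducts, here with ipso loss of silicon, and it gives 17.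

**Step 13.**
- Intramolecular dehydration of the vicinal diacid under the redox-condensation conditions, followed by acylative (retentive) esterification, would erode the side-chain configuration.
- Elimination from the activated alcohol and a stalled second esterification are further leaks.

The fallback sets out from 23 and 20 and returns at 24. The alcohol is turned into a discrete electrophile, so the acids are never activated. Tf2O and 2,6-lutidine in CH2Cl2 at −78 °C give benzyl (2S)-3-[3,4-bis(benzyloxy)phenyl]-2-[(trifluoromethyl)sulfonyloxy]propanoate F2. Treatment of 20 with Cs2CO3 (1 equiv) and this triflate (2.2 equiv) in DMF at −20 °C → rt forms both esters by carboxylate SN2 with inversion, and no base is left over once 24 is formed.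

**Step 5.**
- A 1,4 carbon-to-oxygen silyl shift (Brook type) in the potassium aldolate would strip the directing silicon.
- Alkoxide attack at silicon would have the same effect.
- The ortho substituent may also erode the E/Z selectivity.

The fallback sets out from 7 and returns at 9. Trimethyl phosphonoacetate is alkylated with allyl bromoacetate (NaH, THF) to 4-allyl 1-methyl 2-(dimethoxyphosphoryl)butanedioate F3. Its Horner–Wadsworth–Emmons reaction with 7 (LiCl, DBU, MeCN, 0 °C → rt), in which the oxyanion is lithium-bound and collapses at once, gives 4-allyl 1-methyl (2E)-2-{[3,4-bis(benzyloxy)-2-(trimethylsilyl)phenyl]methylidene}butanedioate F4. Neutral deallylation with Pd(PPh3)4 and morpholine in THF then frees the acid 9.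

**Further compounds**

F1 | step 8 | syn-aldol methyl (2E)-2-[(1R,2R)-1-{[(4R)-4-benzyl-2-oxo-1,3-oxazolidin-3-yl]carbonyl}-2-[3,4-bis(benzyloxy)phenyl]-2-hydroxyethyl]-3-[3,4-bis(benzyloxy)-2-(trimethylsilyl)phenyl]prop-2-enoate | COC(=O)/C(=C/c1ccc(OCc2ccccc2)c(OCc2ccccc2)c1[Si](C)(C)C)[C@H]([C@@H](O)c1ccc(OCc2ccccc2)c(OCc2ccccc2)c1)C(=O)N1[C@H](Cc2ccccc2)COC1=O
F2 | step 13 | benzyl (2S)-3-[3,4-bis(benzyloxy)phenyl]-2-[(trifluoromethyl)sulfonyloxy]propanoate | O=S(=O)(O[C@@H](Cc1ccc(OCc2ccccc2)c(OCc2ccccc2)c1)C(=O)OCc1ccccc1)C(F)(F)F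
F3 | step 5 | 4-allyl 1-methyl 2-(dimethoxyphosphoryl)butanedioate | COC(=O)C(CC(=O)OCC=C)P(=O)(OC)OC
F4 | step 5 | 4-allyl 1-methyl (2E)-2-{[3,4-bis(benzyloxy)-2-(trimethylsilyl)phenyl]methylidene}butanedioate | COC(=O)/C(CC(=O)OCC=C)=C/c1ccc(OCc2ccccc2)c(OCc2ccccc2)c1[Si](C)(C)C
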